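The oxolane ring (O1, C2–C5) is cut at C2–C3 and C4–C5. Its C2–O1–C5 segment is the carbonyl ylide of 3,4,5-trimethoxybenzaldehyde; the cis C3 hydroxymethyl and C4 benzyl carbons are tied back as the carbonyl and the γ-carbon of a γ-aryl butenolide. One [3+2] cycloaddition, anti to the γ-aryl group, forms both bonds, closes the oxolane as a cis-fused 3,7-dioxabicyclo[3.3.0]octan-2-one and sets C2, C3 and C4; the directing benzylic lactone C–O bond is later hydrogenolysed, leaving no trace. The precursors are (S)-5-(3,4,5-trimethoxyphenyl)furan-2(5H)-one and the α-chloro (trimethylsilyl)methyl ether of the aldehyde, unmasked by fluoride.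

Key step: step 4

Assumption: both enantiomers of ProPhenol (2,6-bis{[2-(hydroxydiphenylmethyl)pyrrolidin-1-yl]methyl}-4-methylphenol) are commercial; the one that transfers the alkynyl group to the Si face of 1, giving R-configured 3, is selected by a Mosher ester check on the first run.

Remark on the chemistry: once the γ-carbon has become the C4 benzyl group, any acid that ionises the C2–O1 bond would let the trimethoxybenzyl ring close onto C2 (aryltetralin formation). C2 is therefore fixed and purified at the bicyclic stage 9, and every later step is acid-free.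

Step 1
Reactants: 1 3,4,5-trimethoxybenzaldehyde; 2 methyl propiolate
Product: 3 methyl (R)-4-hydroxy-4-(3,4,5-trimethoxyphenyl)but-2-ynoate
Conditions: Me2Zn (3 equiv), ProPhenol (10 mol%, Si-face-selective enantiomer), Ph3PO (20 mol%), toluene, 4 °C; aq. NH4Cl
Reagents that add atoms: none
Why: Zinc–ProPhenol-catalysed asymmetric alkynylation, in which the zinc acetylide of 2 is transferred to the Si face of the aryl aldehyde inside the chiral dinuclear zinc pocket and sets the carbinol carbon as R (alkynyl outranks aryl in the CIP order, so this R centre is the one that becomes S in 5).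

Step 2
Reactants: 3 methyl (R)-4-hydroxy-4-(3,4,5-trimethoxyphenyl)but-2-ynoate
Product: 5 (S)-5-(3,4,5-trimethoxyphenyl)furan-2(5H)-one, via Z-hydroxy enoate 4 (not isolated)
Conditions: H2 (1 atm), Pd/CaCO3 poisoned with Pb(OAc)2 (Lindlar), EtOAc, rt; filter; PPTS (5 mol%), CH2Cl2, rt
Reagents that add atoms: none
Why: Lindlar semihydrogenation adds H2 syn to give the Z-enoate, whose hydroxyl then lactonises onto the cis ester under mild acid with loss of methanol; no bond to the carbinol carbon is broken, so the configuration is kept and only the descriptor changes to S because the alkene carbon ranks below aryl.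

Step 3
Reactants: 1 3,4,5-trimethoxybenzaldehyde; 6 (trimethylsilyl)methanol
Product: 7 α-chloro-3,4,5-trimethoxybenzyl (trimethylsilyl)methyl ether (racemic at the chloro carbon)
Conditions: Me3SiCl (3 equiv), CH2Cl2, 0 °C → rt; volatiles removed, used crude at once
Reagents that add atoms: chlorotrimethylsilane, C[Si](C)(C)Cl
Why: α-Chloro ether formation from aldehyde, alcohol and a chloride source, in which the hemiacetal ionises to the aryl-stabilised oxocarbenium ion, chloride adds, and Me3SiCl removes the water as hexamethyldisiloxane so that the equilibrium lies on the side of 7.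

Step 4
Reactants: 5 (S)-5-(3,4,5-trimethoxyphenyl)furan-2(5H)-one; 7 α-chloro-3,4,5-trimethoxybenzyl (trimethylsilyl)methyl ether
Product: 9 (3S,3aR,6S,6aS)-3,6-bis(3,4,5-trimethoxyphenyl)tetrahydro-1H,3H-furo[3,4-c]furan-1-one, via carbonyl ylide 8 (not isolated)
Conditions: CsF (2.5 equiv, dried), MeCN, 0 °C → rt, 7 (2 equiv) added over 2 h
Reagents that add atoms: none
Why: Fluoride attacks silicon of 7 (which is in equilibrium with its oxocarbenium chloride) and 1,3-elimination of Me3SiF and chloride releases the non-stabilised, E-configured carbonyl ylide 8, which adds in a concerted suprafacial [3+2] cycloaddition across the α,β double bond of 5. The closest known reaction type is the cycloaddition of fluoride-generated silylmethyl-ether carbonyl ylides with acrylates, maleates and enones. The oxolane ring is closed by the cycloaddition itself, the C2–C3 and C4–C5 bonds forming in one ring-forming event, which can only give the cis-fused bicycle. C3 and C4 are set together by approach to the butenolide face opposite the γ-aryl group, so the existing stereocentre of 5 controls both, and suprafacial addition fixes them cis. C2 is controlled by the ylide: the E ylide in the exo arrangement, aryl turned away from the lactone, should place the C2 aryl on the convex face trans to the C3 carbonyl carbon, and any C2 epimer is removed by chromatography at this stage. The step needs the CH2 terminus to bond to the β-carbon, secured by the larger ylide HOMO coefficient at the unsubstituted terminus meeting the larger LUMO coefficient at the β-carbon and by the small CH2 end being the one that can sit next to the γ-aryl group, and it needs 5 to keep its configuration, which sparingly soluble CsF and slow addition of 7 favour by keeping the medium near neutral.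

Step 5
Reactants: 9 (3S,3aR,6S,6aS)-3,6-bis(3,4,5-trimethoxyphenyl)tetrahydro-1H,3H-furo[3,4-c]furan-1-one
Product: 10 (2S,3S,4R)-2-(3,4,5-trimethoxyphenyl)-4-[(3,4,5-trimethoxyphenyl)methyl]oxolane-3-carboxylic acid
Conditions: H2 (1 atm), 10% Pd/C, pyridine (0.5 equiv), EtOAc–MeOH, rt; aq. NaH2PO4 wash
Reagents that add atoms: none
Why: Catalytic hydrogenolysis of a benzylic C–O bond under neutral conditions, in which the lactone carboxylate is a much better leaving group on palladium than the alkoxide of the oxolane and pyridine further suppresses benzyl ether cleavage, so only the γ-carbon should be reduced to the CH2 of the C4 benzyl group while C2, C3 and C4 keep their configuration.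

Step 6
Reactants: 10 (2S,3S,4R)-2-(3,4,5-trimethoxyphenyl)-4-[(3,4,5-trimethoxyphenyl)methyl]oxolane-3-carboxylic acid
Product: 11 [(2S,3R,4R)-2-(3,4,5-trimethoxyphenyl)-4-[(3,4,5-trimethoxyphenyl)methyl]oxolan-3-yl]methanol
Conditions: BH3·THF (3 equiv), THF, 0 °C → rt; aq. NaHCO3 work-up
Reagents that add atoms: none
Why: Borane reduction of a carboxylic acid through its acyloxyborane, which is chemoselective and needs neither acid nor base, so C3 cannot epimerise and the C2–O1 bond cannot ionise (a C2 cation would be trapped by the trimethoxybenzyl ring in a Friedel–Crafts closure).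

Compound list
1 | 3,4,5-trimethoxybenzaldehyde | COc1cc(C=O)cc(OC)c1OC | starting material
2 | methyl propiolate | C#CC(=O)OC | starting material
3 | methyl (R)-4-hydroxy-4-(3,4,5-trimethoxyphenyl)but-2-ynoate | COC(=O)C#C[C@H](O)c1cc(OC)c(OC)c(OC)c1 | intermediate
4 | methyl (S,Z)-4-hydroxy-4-(3,4,5-trimethoxyphenyl)but-2-enoate (not isolated) | COC(=O)/C=C\[C@H](O)c1cc(OC)c(OC)c(OC)c1 | intermediate
5 | (S)-5-(3,4,5-trimethoxyphenyl)furan-2(5H)-one | O=C1O[C@H](c2cc(OC)c(OC)c(OC)c2)C=C1 | intermediate
6 | (trimethylsilyl)methanol | C[Si](C)(C)CO | starting material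
7 | α-chloro-3,4,5-trimethoxybenzyl (trimethylsilyl)methyl ether, racemic at the chloro carbon | COc1cc(C(Cl)OC[Si](C)(C)C)cc(OC)c1OC | intermediate
8 | (E)-carbonyl ylide, [(3,4,5-trimethoxyphenyl)methylidene]oxonium methylide (not isolated) | COc1cc(/C=[O+]/[CH2-])cc(OC)c1OC | intermediate
9 | (3S,3aR,6S,6aS)-3,6-bis(3,4,5-trimethoxyphenyl)tetrahydro-1H,3H-furo[3,4-c]furan-1-one; cis-fused (1S,4S,5R,8S)-4,8-diaryl-3,7-dioxabicyclo[3.3.0]octan-2-one (each ring oxygen is one atom away from the ring-fusion carbons, hence 3,7) | O=C1O[C@H](c2cc(OC)c(OC)c(OC)c2)[C@H]2CO[C@H](c3cc(OC)c(OC)c(OC)c3)[C@@H]12 | intermediate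
10 | (2S,3S,4R)-2-(3,4,5-trimethoxyphenyl)-4-[(3,4,5-trimethoxyphenyl)methyl]oxolane-3-carboxylic acid | COc1cc(C[C@H]2CO[C@H](c3cc(OC)c(OC)c(OC)c3)[C@H]2C(=O)O)cc(OC)c1OC | intermediate
11 | [(2S,3R,4R)-2-(3,4,5-trimethoxyphenyl)-4-[(3,4,5-trimethoxyphenyl)methyl]oxolan-3-yl]methanol (2,3-trans, 3,4-cis) | COc1cc(C[C@H]2CO[C@H](c3cc(OC)c(OC)c(OC)c3)[C@H]2CO)cc(OC)c1OC | target

Total step count: 6. Longest linear sequence: 5 steps (steps 1, 2, 4, 5, 6); step 3 is a one-step side branch.

Steps most likely to fail

1. Step 4 (key step). What may go wrong: fluoride may deprotonate the γ-position of 5 faster than the ylide is trapped, so that enantiopurity is lost before the cycloaddition. The ylide may also add with reversed orientation or with its aryl group endo (C2 epimer), which lowers throughput. The fallback sets out from 1 and comes back at 11; it closes the oxolane last by etherification instead of cycloaddition, using dibenzylbutyrolactone chemistry. Stobbe condensation of 1 with dimethyl succinate (NaOMe, MeOH) should give (E)-3-(methoxycarbonyl)-4-(3,4,5-trimethoxyphenyl)but-3-enoic acid F1. Asymmetric hydrogenation over [Rh(cod)2]BF4/Et-DuPhos (ligand enantiomer giving the R acid) should give (R)-3-(methoxycarbonyl)-4-(3,4,5-trimethoxyphenyl)butanoic acid F2. Reduction of its ester group as the carboxylate salt with Ca(BH4)2, then acidification, should give (R)-4-[(3,4,5-trimethoxyphenyl)methyl]oxolan-2-one F3. Its lithium enolate (LiN(SiMe3)2, THF, −78 °C) should add to a second equivalent of 1 trans to the benzyl group, giving (3S,4R)-3-[hydroxy(3,4,5-trimethoxyphenyl)methyl]-4-[(3,4,5-trimethoxyphenyl)methyl]oxolan-2-one F4; both carbinol epimers are usable. LiAlH4 should then give (2R,3R)-2-[hydroxy(3,4,5-trimethoxyphenyl)methyl]-3-[(3,4,5-trimethoxyphenyl)methyl]butane-1,4-diol F5. A short exposure to catalytic camphorsulfonic acid (CH2Cl2, 0 °C, quenched with Et3N) ionises the benzylic alcohol, and the primary hydroxyl on the benzyl-bearing carbon captures the cation to close the oxolane 2,3-trans under kinetic control, giving 11.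

2. Step 5. What may go wrong: hydrogenolysis of the second benzylic C–O bond (C2–O1 of the oxolane) may compete with lactone cleavage, or the lactone cleavage may stall under the ether-sparing conditions. The fallback sets out from 9 and comes back at 11; it uses radical deoxygenation, which can only touch a derivatised hydroxyl. LiAlH4 should reduce the lactone to [(2S,3R,4R)-4-[(S)-hydroxy(3,4,5-trimethoxyphenyl)methyl]-2-(3,4,5-trimethoxyphenyl)oxolan-3-yl]methanol F6. Silylation of the primary hydroxyl (t-BuMe2SiCl, imidazole) should give the primary tert-butyldimethylsilyl ether of that diol F7. 1,1′-Thiocarbonyldiimidazole should convert the benzylic hydroxyl into the O-benzylic imidazole-1-carbothioate F8. Bu3SnH with AIBN in toluene at 80 °C should remove the benzylic oxygen to give the tert-butyldimethylsilyl ether of 11 F9. Bu4NF then releases 11.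

3. Step 3. What may go wrong: incomplete conversion and reversion of the moisture-sensitive, readily ionised chloro ether to aldehyde and symmetrical acetal, which would starve the key step of ylide. The fallback sets out from 1 and 6 and comes back at 7; it replaces the direct condensation by cleavage of an isolable acetal. Acid-catalysed acetalisation (2.2 equiv of 6, catalytic TsOH, toluene, azeotropic water removal) should give 3,4,5-trimethoxybenzaldehyde bis[(trimethylsilyl)methyl] acetal F10, which can be purified and stored. Acetyl chloride (1.1 equiv, CH2Cl2, 0 °C → rt) then exchanges one alkoxy group for chloride to give 7; the co-formed ester is inert in step 4.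

Further compounds
F1 | step 4 | (E)-3-(methoxycarbonyl)-4-(3,4,5-trimethoxyphenyl)but-3-enoic acid | COC(=O)/C(CC(=O)O)=C/c1cc(OC)c(OC)c(OC)c1
F2 | step 4 | (R)-3-(methoxycarbonyl)-4-(3,4,5-trimethoxyphenyl)butanoic acid | COC(=O)[C@H](Cc1cc(OC)c(OC)c(OC)c1)CC(=O)O
F3 | step 4 | (R)-4-[(3,4,5-trimethoxyphenyl)methyl]oxolan-2-one | O=C1C[C@@H](Cc2cc(OC)c(OC)c(OC)c2)CO1
F4 | step 4 | (3S,4R)-3-[hydroxy(3,4,5-trimethoxyphenyl)methyl]-4-[(3,4,5-trimethoxyphenyl)methyl]oxolan-2-one, carbinol epimers | O=C1OC[C@H](Cc2cc(OC)c(OC)c(OC)c2)[C@H]1C(O)c1cc(OC)c(OC)c(OC)c1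
F5 | step 4 | (2R,3R)-2-[hydroxy(3,4,5-trimethoxyphenyl)methyl]-3-[(3,4,5-trimethoxyphenyl)methyl]butane-1,4-diol, carbinol epimers | OC[C@H](Cc1cc(OC)c(OC)c(OC)c1)[C@H](CO)C(O)c1cc(OC)c(OC)c(OC)c1
F6 | step 5 | [(2S,3R,4R)-4-[(S)-hydroxy(3,4,5-trimethoxyphenyl)methyl]-2-(3,4,5-trimethoxyphenyl)oxolan-3-yl]methanol | O[C@H](c1cc(OC)c(OC)c(OC)c1)[C@H]2CO[C@H](c3cc(OC)c(OC)c(OC)c3)[C@H]2CO
F7 | step 5 | primary tert-butyldimethylsilyl ether of F6 | O[C@H](c1cc(OC)c(OC)c(OC)c1)[C@H]2CO[C@H](c3cc(OC)c(OC)c(OC)c3)[C@H]2CO[Si](C)(C)C(C)(C)C
F8 | step 5 | O-benzylic imidazole-1-carbothioate of F7 | S=C(O[C@H](c1cc(OC)c(OC)c(OC)c1)[C@H]2CO[C@H](c3cc(OC)c(OC)c(OC)c3)[C@H]2CO[Si](C)(C)C(C)(C)C)n4ccnc4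
F9 | step 5 | tert-butyldimethylsilyl ether of 11 | COc1cc(C[C@H]2CO[C@H](c3cc(OC)c(OC)c(OC)c3)[C@H]2CO[Si](C)(C)C(C)(C)C)cc(OC)c1OC
F10 | step 3 | 3,4,5-trimethoxybenzaldehyde bis[(trimethylsilyl)methyl] acetal | COc1cc(C(OC[Si](C)(C)C)OC[Si](C)(C)C)cc(OC)c1OC
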